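**Plan**

1. Retrosynthesis: the enone C=C is cut first (Claisen–Schmidt), then the acetyl–ring A bond (Stille coupling of an aryl iodide), then the C4–ring A bond (Negishi coupling of an enol triflate of a tetrahydropyran-4-one, followed by alkene hydrogenation).
2. The pyranone is cut at C5–C6. In the ring O1/C2 (arylethyl)/C3/C4 (ring A)/C5/C6 (4-hydroxyphenyl), C6 carries both O1 and a para-oxygenated aryl group, so it is the CH2 of a 4-alkoxybenzyl ether at a higher oxidation level; DDQ can turn that CH2 into an oxocarbenium carbon that an enol acetate spanning C4/C5 attacks.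
3. Further back, O1–C6 is cut (benzyl imidate etherification), the enol acetate returns to a terminal alkyne, and C2–C3 is cut (propargylboration of a 3-arylpropanal).
4. Forward order: chain with C2 → benzyl ether → enol acetate → tetrahydropyranone (the only ring made) → ring A at C4 → hydrogenation → acetyl group → chalcone → removal of four acetal groups.
5. Stereochemistry: C2 (S) from the chiral phosphoric acid-catalysed propargylation; C6 (S) from the chair transition state of the cyclisation, relayed from C2 (2,6-cis); C4 (R) from axial hydrogen delivery to the C4 radical, which puts ring A equatorial (all-cis, 2S,4R,6S).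

Key step: step 9

Assumption: the (R)-configured phosphoric acid is taken to deliver the propargyl group to the Re face of the aldehyde, as in its aldehyde allylborations; should MTPA-ester analysis of 7 show the opposite sense, the (S)-catalyst is used.

**Route**

Step 1
Reactants: 1 3-(4-hydroxyphenyl)propanoic acid
Product: 2 3-[4-(pivaloyloxy)phenyl]propanoic acid
Conditions: NaOH (2 equiv), H2O/THF, 0 °C; t-BuCOCl (1.05 equiv); then aq. HCl
Reagents that add atoms: pivaloyl chloride, CC(C)(C)C(=O)Cl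
Why: Schotten–Baumann O-acylation, in which the phenoxide is far more nucleophilic than the carboxylate, so one equivalent of acid chloride should give the aryl ester and the acid is recovered on acidification.

Step 2
Reactants: 2 3-[4-(pivaloyloxy)phenyl]propanoic acid
Product: 3 4-(3-hydroxypropyl)phenyl pivalate
Conditions: BH3·SMe2, THF, 0 °C → rt; MeOH quench, aqueous work-up
Reagents that add atoms: none
Why: Borane reduces a carboxylic acid through its acyloxyborane much faster than an ester, so the hindered aryl pivalate should remain (chemoselective borane reduction).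

Step 3
Reactants: 3 4-(3-hydroxypropyl)phenyl pivalate
Product: 4 4-(3-oxopropyl)phenyl pivalate
Conditions: TEMPO (cat.), PhI(OAc)2, CH2Cl2, rt
Reagents that add atoms: none
Why: Oxoammonium (TEMPO) oxidation of a primary alcohol stops at the aldehyde and is neutral enough for the aryl ester.

Step 4
Reactants: 4 4-(3-oxopropyl)phenyl pivalate; 5 allenylboronic acid pinacol ester
Product: 7 4-[(3S)-3-hydroxyhex-5-yn-1-yl]phenyl pivalate, via pinacol borate ester 6 (not isolated)
Conditions: (R)-TRIP [(R)-3,3'-bis(2,4,6-triisopropylphenyl)-1,1'-binaphthyl-2,2'-diyl hydrogen phosphate, 10 mol %], 4 Å MS, toluene, 0 °C; aqueous work-up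
Reagents that add atoms: none
Why: Chiral phosphoric acid-catalysed propargylboration, in which the acid organises boronate and aldehyde in a closed six-membered transition state, SE2' transfer from the allenyl boronate gives only the homopropargylic alcohol, and the (R)-catalyst is expected to direct attack to the Re face, which corresponds to the (S) carbinol (C2 of the later ring); borate 6 is hydrolysed on work-up.

Step 5
Reactants: 8 4-(methoxymethoxy)benzaldehyde
Product: 9 [4-(methoxymethoxy)phenyl]methanol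
Conditions: NaBH4, MeOH, 0 °C
Reagents that add atoms: none
Why: Borohydride reduction of an aromatic aldehyde; the aryl acetal is inert to hydride.

Step 6
Reactants: 9 [4-(methoxymethoxy)phenyl]methanol
Product: 10 4-(methoxymethoxy)benzyl 2,2,2-trichloroacetimidate
Conditions: Cl3CCN, DBU (cat.), CH2Cl2, 0 °C; used crude after filtration through basic alumina
Reagents that add atoms: trichloroacetonitrile, ClC(Cl)(Cl)C#N
Why: Base-catalysed addition of the alcohol to the nitrile (trichloroacetimidate formation) gives the benzyl donor without any acid.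

Step 7
Reactants: 7 4-[(3S)-3-hydroxyhex-5-yn-1-yl]phenyl pivalate; 10 4-(methoxymethoxy)benzyl 2,2,2-trichloroacetimidate
Product: 11 4-[(3S)-3-{[4-(methoxymethoxy)benzyl]oxy}hex-5-yn-1-yl]phenyl pivalate
Conditions: La(OTf)3 (5 mol %), toluene, rt
Reagents that add atoms: none
Why: Acid-catalysed trichloroacetimidate benzylation, in which the imidate ionises to a 4-alkoxybenzyl cation that the secondary alcohol captures under conditions mild enough for pivalate, alkyne and aryl acetal; the carbinol centre is not involved.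

Step 8
Reactants: 11 4-[(3S)-3-{[4-(methoxymethoxy)benzyl]oxy}hex-5-yn-1-yl]phenyl pivalate
Product: 12 4-[(3S)-5-acetoxy-3-{[4-(methoxymethoxy)benzyl]oxy}hex-5-en-1-yl]phenyl pivalate
Conditions: [RuCl2(p-cymene)]2 (cat.), P(2-furyl)3, Na2CO3 (cat.), AcOH, toluene, 80 °C
Reagents that add atoms: acetic acid, CC(=O)O
Why: Ruthenium-catalysed Markovnikov addition of a carboxylic acid to a terminal alkyne should give the 2-acetoxy-1-alkene regioselectively, with ethers and esters tolerated.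

Step 9
Reactants: 12 4-[(3S)-5-acetoxy-3-{[4-(methoxymethoxy)benzyl]oxy}hex-5-en-1-yl]phenyl pivalate
Product: 15 4-{2-[(2S,6S)-6-[4-(methoxymethoxy)phenyl]-4-oxotetrahydro-2H-pyran-2-yl]ethyl}phenyl pivalate (2,6-cis), via (E)-aryl oxocarbenium ion 13 (not isolated), via O-acetyl oxocarbenium ion 14 (not isolated)
Conditions: DDQ (2 equiv), 2,6-dichloropyridine (4 equiv), LiClO4 (cat.), 4 Å MS, ClCH2CH2Cl, rt
Reagents that add atoms: none
Why: DDQ removes a hydride (electron transfer, then hydrogen loss) from the ether CH2 of 12, which is activated by the ether oxygen and by the para-alkoxy group of its arene, to give the (E)-aryl oxocarbenium ion 13; the terminal carbon of the enol acetate then attacks the cationic carbon (C5–C6 bond), and the resulting O-acetyl oxocarbenium ion 14 gives up its acetyl group to leave the ketone. The closest known reaction type is the DDQ-mediated oxidative C–H cyclisation of 4-methoxybenzyl ethers carrying an enol acetate, a Prins-type closure of an oxidatively generated oxocarbenium ion that gives 2,6-cis-tetrahydropyran-4-ones. The one ring formed, the tetrahydropyranone, closes in the 6-endo mode. The new stereocentre C6 is controlled by the existing C2 centre through a chair transition state in which the (E)-oxocarbenium geometry places the aryl group and the C2 arylethyl chain both equatorial, hence 2,6-cis (6S). The step needs hydride abstraction at this one CH2 only: the other arene is deactivated by its pivalate and its benzylic CH2 has no oxygen, the OCH2O group is not benzylic, the C6–H of the product is tertiary and poorly aligned, and 2,6-dichloropyridine buffers the acidic hydroquinone so that acetal and enol acetate survive.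

Step 10
Reactants: 15 4-{2-[(2S,6S)-6-[4-(methoxymethoxy)phenyl]-4-oxotetrahydro-2H-pyran-2-yl]ethyl}phenyl pivalate
Product: 16 4-{2-[(2S,6S)-6-[4-(methoxymethoxy)phenyl]-4-(trifluoromethanesulfonyloxy)-3,6-dihydro-2H-pyran-2-yl]ethyl}phenyl pivalate (C4=C5 isomer) and 17 4-{2-[(2S,6S)-6-[4-(methoxymethoxy)phenyl]-4-(trifluoromethanesulfonyloxy)-5,6-dihydro-2H-pyran-2-yl]ethyl}phenyl pivalate (C3=C4 isomer), kept as the mixture
Conditions: KN(SiMe3)2, THF, −78 °C; N-(5-chloropyridin-2-yl)bis(trifluoromethanesulfonimide), −78 °C; aq. NH4Cl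
Reagents that add atoms: N-(5-chloropyridin-2-yl)-1,1,1-trifluoro-N-(trifluoromethanesulfonyl)methanesulfonamide, O=S(=O)(N(c1ccc(Cl)cn1)S(=O)(=O)C(F)(F)F)C(F)(F)F
Why: Kinetic enolate formation and O-sulfonylation (enol triflate synthesis) at −78 °C, cold enough to prevent β-elimination of the ring oxygen; the ketone enolises to either side, so both regioisomers are expected, which is harmless because both lead to the same C4 radical in step 13.

Step 11
Reactants: 18 5-methoxyresorcinol
Product: 19 1-methoxy-3,5-bis(methoxymethoxy)benzene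
Conditions: NaH, DMF, 0 °C; MeOCH2Cl, 0 °C → rt
Reagents that add atoms: chloromethyl methyl ether, COCCl
Why: O-alkylation of both phenoxides (Williamson-type acetal formation) installs groups that later direct metalation.

Step 12
Reactants: 16 and 17 (mixture of enol triflates); 19 1-methoxy-3,5-bis(methoxymethoxy)benzene
Product: 22 4-{2-[(2S,6S)-4-[4-methoxy-2,6-bis(methoxymethoxy)phenyl]-6-[4-(methoxymethoxy)phenyl]-3,6-dihydro-2H-pyran-2-yl]ethyl}phenyl pivalate and 23 4-{2-[(2S,6S)-4-[4-methoxy-2,6-bis(methoxymethoxy)phenyl]-6-[4-(methoxymethoxy)phenyl]-5,6-dihydro-2H-pyran-2-yl]ethyl}phenyl pivalate, via aryllithium 20 (not isolated), via arylzinc chloride 21 (not isolated)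
Conditions: 19, n-BuLi, THF, 0 °C; ZnCl2, 0 °C → rt; then 16/17, Pd2(dba)3 (cat.), SPhos, THF, 60 °C
Reagents that add atoms: none
Why: Directed ortho-lithiation at the carbon flanked by both methoxymethoxy groups (the most acidic, doubly chelated site), transmetalation to zinc and Negishi coupling, in which a zerovalent palladium catalyst with a bulky biaryl phosphine accepts the doubly ortho-substituted arylzinc while the pivalate is left alone.

Step 13
Reactants: 22 and 23 (mixture of 4-aryl dihydropyrans)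
Product: 24 4-{2-[(2S,4R,6S)-4-[4-methoxy-2,6-bis(methoxymethoxy)phenyl]-6-[4-(methoxymethoxy)phenyl]tetrahydro-2H-pyran-2-yl]ethyl}phenyl pivalate (all-cis)
Conditions: Mn(dpm)3 (cat.; dpm = 2,2,6,6-tetramethylheptane-3,5-dionate), PhSiH3, t-BuOOH, i-PrOH, rt, argon
Reagents that add atoms: none
Why: Hydrogen-atom-transfer hydrogenation by a manganese hydride, in which a hydrogen atom adds to C5 or C3 so that both alkenes give the same tertiary C4 radical, and the second hydrogen is delivered axially so that the bulky aryl group ends up equatorial and cis to the groups at C2 and C6 (4R); the benzylic C–O bonds, which hydrogenolysis could cleave, are not at risk.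

Step 14
Reactants: 24 4-{2-[(2S,4R,6S)-4-[4-methoxy-2,6-bis(methoxymethoxy)phenyl]-6-[4-(methoxymethoxy)phenyl]tetrahydro-2H-pyran-2-yl]ethyl}phenyl pivalate
Product: 25 4-{2-[(2S,4R,6S)-4-[3-iodo-4-methoxy-2,6-bis(methoxymethoxy)phenyl]-6-[4-(methoxymethoxy)phenyl]tetrahydro-2H-pyran-2-yl]ethyl}phenyl pivalate
Conditions: N-iodosuccinimide (1.0 equiv), MeCN, 0 °C, dark
Reagents that add atoms: N-iodosuccinimide, O=C1CCC(=O)N1I
Why: Electrophilic aromatic iodination should occur only on the ring with three oxygen donors, whose two free positions are equivalent by rotation about the C4–aryl bond, so a single monoiodide is expected.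

Step 15
Reactants: 25 4-{2-[(2S,4R,6S)-4-[3-iodo-4-methoxy-2,6-bis(methoxymethoxy)phenyl]-6-[4-(methoxymethoxy)phenyl]tetrahydro-2H-pyran-2-yl]ethyl}phenyl pivalate
Product: 27 4-{2-[(2S,4R,6S)-4-[3-acetyl-4-methoxy-2,6-bis(methoxymethoxy)phenyl]-6-[4-(methoxymethoxy)phenyl]tetrahydro-2H-pyran-2-yl]ethyl}phenyl pivalate, via 1-ethoxyvinyl arene 26 (not isolated)
Conditions: Bu3Sn–C(OEt)=CH2, PdCl2(PPh3)2 (cat.), toluene, 100 °C; then 0.5 M aq. HCl, THF, 0 °C, brief
Reagents that add atoms: tributyl(1-ethoxyvinyl)stannane, CCCC[Sn](CCCC)(CCCC)C(=C)OCC; water, O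
Why: Stille coupling with an acetyl anion equivalent followed by mild hydrolysis of the enol ether should give the methyl ketone under conditions that spare the pivalate and, at 0 °C, the aryl acetals.

Step 16
Reactants: 27 4-{2-[(2S,4R,6S)-4-[3-acetyl-4-methoxy-2,6-bis(methoxymethoxy)phenyl]-6-[4-(methoxymethoxy)phenyl]tetrahydro-2H-pyran-2-yl]ethyl}phenyl pivalate; 8 4-(methoxymethoxy)benzaldehyde
Product: 29 (E)-1-{3-[(2S,4R,6S)-2-[2-(4-hydroxyphenyl)ethyl]-6-[4-(methoxymethoxy)phenyl]tetrahydro-2H-pyran-4-yl]-6-methoxy-2,4-bis(methoxymethoxy)phenyl}-3-[4-(methoxymethoxy)phenyl]prop-2-en-1-one, via pivalate-free methyl ketone 28 (not isolated)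
Conditions: KOH (excess, 50 % aq.), EtOH/THF, rt; then aq. NH4Cl/dilute HCl to pH 6
Reagents that add atoms: none
Why: Claisen–Schmidt condensation, in which the methyl ketone enolate adds to the non-enolisable, ether-protected aldehyde and E1cB dehydration gives the (E)-enone, while hydroxide cleaves the aryl pivalate in the same flask.

Step 17
Reactants: 29 (E)-1-{3-[(2S,4R,6S)-2-[2-(4-hydroxyphenyl)ethyl]-6-[4-(methoxymethoxy)phenyl]tetrahydro-2H-pyran-4-yl]-6-methoxy-2,4-bis(methoxymethoxy)phenyl}-3-[4-(methoxymethoxy)phenyl]prop-2-en-1-one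
Product: 30 (E)-1-{2,4-dihydroxy-3-[(2S,4R,6S)-2-[2-(4-hydroxyphenyl)ethyl]-6-(4-hydroxyphenyl)tetrahydro-2H-pyran-4-yl]-6-methoxyphenyl}-3-(4-hydroxyphenyl)prop-2-en-1-one (target)
Conditions: 3 M aq. HCl, MeOH/THF, rt
Reagents that add atoms: none
Why: Acid-catalysed methanolysis of the four aryl methoxymethyl acetals is the usual last step for 2',4'-dihydroxy-6'-methoxy-3'-alkylchalcones; room temperature should keep the chalcone from closing to a flavanone, and reversible ionisation at the benzylic C6–O1 bond would be expected to return to the all-equatorial isomer.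

**Compound list**

1 | 3-(4-hydroxyphenyl)propanoic acid | OC(=O)CCc1ccc(O)cc1 | starting material
2 | 3-[4-(pivaloyloxy)phenyl]propanoic acid | OC(=O)CCc1ccc(OC(=O)C(C)(C)C)cc1 | intermediate
3 | 4-(3-hydroxypropyl)phenyl pivalate | OCCCc1ccc(OC(=O)C(C)(C)C)cc1 | intermediate
4 | 4-(3-oxopropyl)phenyl pivalate | O=CCCc1ccc(OC(=O)C(C)(C)C)cc1 | intermediate
5 | allenylboronic acid pinacol ester | C=C=CB1OC(C)(C)C(C)(C)O1 | starting material
6 | 4-[(3S)-3-[(4,4,5,5-tetramethyl-1,3,2-dioxaborolan-2-yl)oxy]hex-5-yn-1-yl]phenyl pivalate | C#CC[C@H](CCc1ccc(OC(=O)C(C)(C)C)cc1)OB1OC(C)(C)C(C)(C)O1 | intermediate (not isolated)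
7 | 4-[(3S)-3-hydroxyhex-5-yn-1-yl]phenyl pivalate | C#CC[C@H](CCc1ccc(OC(=O)C(C)(C)C)cc1)O | intermediate
8 | 4-(methoxymethoxy)benzaldehyde | COCOc1ccc(C=O)cc1 | starting material
9 | [4-(methoxymethoxy)phenyl]methanol | COCOc1ccc(CO)cc1 | intermediate
10 | 4-(methoxymethoxy)benzyl 2,2,2-trichloroacetimidate | COCOc1ccc(COC(=N)C(Cl)(Cl)Cl)cc1 | intermediate
11 | 4-[(3S)-3-{[4-(methoxymethoxy)benzyl]oxy}hex-5-yn-1-yl]phenyl pivalate | C#CC[C@H](CCc1ccc(OC(=O)C(C)(C)C)cc1)OCc1ccc(OCOC)cc1 | intermediate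
12 | 4-[(3S)-5-acetoxy-3-{[4-(methoxymethoxy)benzyl]oxy}hex-5-en-1-yl]phenyl pivalate | CC(=O)OC(=C)C[C@H](CCc1ccc(OC(=O)C(C)(C)C)cc1)OCc1ccc(OCOC)cc1 | intermediate
13 | (E)-{(3S)-5-acetoxy-1-[4-(pivaloyloxy)phenyl]hex-5-en-3-yl}[4-(methoxymethoxy)benzylidene]oxonium | CC(=O)OC(=C)C[C@H](CCc1ccc(OC(=O)C(C)(C)C)cc1)/[O+]=C/c1ccc(OCOC)cc1 | intermediate (not isolated)
14 | acetyl{(2S,6S)-2-[4-(methoxymethoxy)phenyl]-6-{2-[4-(pivaloyloxy)phenyl]ethyl}tetrahydro-4H-pyran-4-ylidene}oxonium | CC(=O)[O+]=C1C[C@H](CCc2ccc(OC(=O)C(C)(C)C)cc2)O[C@H](c2ccc(OCOC)cc2)C1 | intermediate (not isolated)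
15 | 4-{2-[(2S,6S)-6-[4-(methoxymethoxy)phenyl]-4-oxotetrahydro-2H-pyran-2-yl]ethyl}phenyl pivalate | O=C1C[C@H](CCc2ccc(OC(=O)C(C)(C)C)cc2)O[C@H](c2ccc(OCOC)cc2)C1 | intermediate
16 | 4-{2-[(2S,6S)-6-[4-(methoxymethoxy)phenyl]-4-(trifluoromethanesulfonyloxy)-3,6-dihydro-2H-pyran-2-yl]ethyl}phenyl pivalate | O=S(=O)(OC1=C[C@@H](c2ccc(OCOC)cc2)O[C@@H](CCc2ccc(OC(=O)C(C)(C)C)cc2)C1)C(F)(F)F | intermediate
17 | 4-{2-[(2S,6S)-6-[4-(methoxymethoxy)phenyl]-4-(trifluoromethanesulfonyloxy)-5,6-dihydro-2H-pyran-2-yl]ethyl}phenyl pivalate | O=S(=O)(OC1=C[C@H](CCc2ccc(OC(=O)C(C)(C)C)cc2)O[C@H](c2ccc(OCOC)cc2)C1)C(F)(F)F | intermediate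
18 | 5-methoxyresorcinol | COc1cc(O)cc(O)c1 | starting material
19 | 1-methoxy-3,5-bis(methoxymethoxy)benzene | COCOc1cc(OC)cc(OCOC)c1 | intermediate
20 | [4-methoxy-2,6-bis(methoxymethoxy)phenyl]lithium | [Li]c1c(OCOC)cc(OC)cc1OCOC | intermediate (not isolated)
21 | chloro[4-methoxy-2,6-bis(methoxymethoxy)phenyl]zinc | Cl[Zn]c1c(OCOC)cc(OC)cc1OCOC | intermediate (not isolated)
22 | 4-{2-[(2S,6S)-4-[4-methoxy-2,6-bis(methoxymethoxy)phenyl]-6-[4-(methoxymethoxy)phenyl]-3,6-dihydro-2H-pyran-2-yl]ethyl}phenyl pivalate | COCOc1cc(OC)cc(OCOC)c1C2=C[C@@H](c3ccc(OCOC)cc3)O[C@@H](CCc3ccc(OC(=O)C(C)(C)C)cc3)C2 | intermediate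
23 | 4-{2-[(2S,6S)-4-[4-methoxy-2,6-bis(methoxymethoxy)phenyl]-6-[4-(methoxymethoxy)phenyl]-5,6-dihydro-2H-pyran-2-yl]ethyl}phenyl pivalate | COCOc1cc(OC)cc(OCOC)c1C2=C[C@H](CCc3ccc(OC(=O)C(C)(C)C)cc3)O[C@H](c3ccc(OCOC)cc3)C2 | intermediate
24 | 4-{2-[(2S,4R,6S)-4-[4-methoxy-2,6-bis(methoxymethoxy)phenyl]-6-[4-(methoxymethoxy)phenyl]tetrahydro-2H-pyran-2-yl]ethyl}phenyl pivalate | COCOc1cc(OC)cc(OCOC)c1[C@@H]2C[C@H](CCc3ccc(OC(=O)C(C)(C)C)cc3)O[C@H](c3ccc(OCOC)cc3)C2 | intermediate
25 | 4-{2-[(2S,4R,6S)-4-[3-iodo-4-methoxy-2,6-bis(methoxymethoxy)phenyl]-6-[4-(methoxymethoxy)phenyl]tetrahydro-2H-pyran-2-yl]ethyl}phenyl pivalate | COCOc1c(I)c(OC)cc(OCOC)c1[C@@H]2C[C@H](CCc3ccc(OC(=O)C(C)(C)C)cc3)O[C@H](c3ccc(OCOC)cc3)C2 | intermediate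
26 | 4-{2-[(2S,4R,6S)-4-[3-(1-ethoxyvinyl)-4-methoxy-2,6-bis(methoxymethoxy)phenyl]-6-[4-(methoxymethoxy)phenyl]tetrahydro-2H-pyran-2-yl]ethyl}phenyl pivalate | COCOc1c(C(=C)OCC)c(OC)cc(OCOC)c1[C@@H]2C[C@H](CCc3ccc(OC(=O)C(C)(C)C)cc3)O[C@H](c3ccc(OCOC)cc3)C2 | intermediate (not isolated)
27 | 4-{2-[(2S,4R,6S)-4-[3-acetyl-4-methoxy-2,6-bis(methoxymethoxy)phenyl]-6-[4-(methoxymethoxy)phenyl]tetrahydro-2H-pyran-2-yl]ethyl}phenyl pivalate | COCOc1c(C(C)=O)c(OC)cc(OCOC)c1[C@@H]2C[C@H](CCc3ccc(OC(=O)C(C)(C)C)cc3)O[C@H](c3ccc(OCOC)cc3)C2 | intermediate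
28 | 1-{3-[(2S,4R,6S)-2-[2-(4-hydroxyphenyl)ethyl]-6-[4-(methoxymethoxy)phenyl]tetrahydro-2H-pyran-4-yl]-6-methoxy-2,4-bis(methoxymethoxy)phenyl}ethan-1-one | COCOc1c(C(C)=O)c(OC)cc(OCOC)c1[C@@H]2C[C@H](CCc3ccc(O)cc3)O[C@H](c3ccc(OCOC)cc3)C2 | intermediate (not isolated)
29 | (E)-1-{3-[(2S,4R,6S)-2-[2-(4-hydroxyphenyl)ethyl]-6-[4-(methoxymethoxy)phenyl]tetrahydro-2H-pyran-4-yl]-6-methoxy-2,4-bis(methoxymethoxy)phenyl}-3-[4-(methoxymethoxy)phenyl]prop-2-en-1-one | COCOc1c(C(=O)/C=C/c2ccc(OCOC)cc2)c(OC)cc(OCOC)c1[C@@H]2C[C@H](CCc3ccc(O)cc3)O[C@H](c3ccc(OCOC)cc3)C2 | intermediate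
30 | (E)-1-{2,4-dihydroxy-3-[(2S,4R,6S)-2-[2-(4-hydroxyphenyl)ethyl]-6-(4-hydroxyphenyl)tetrahydro-2H-pyran-4-yl]-6-methoxyphenyl}-3-(4-hydroxyphenyl)prop-2-en-1-one | COc1cc(O)c([C@@H]2C[C@H](CCc3ccc(O)cc3)O[C@H](c3ccc(O)cc3)C2)c(O)c1C(=O)/C=C/c1ccc(O)cc1 | target

**Step count**

Total: 17 steps. Longest linear sequence: 14 steps (steps 1–4, 7–10 and 12–17, from acid 1).

**Steps most likely to fail**

Step 9. Hydride abstraction may be slow with the acetal-type para substituent, or the oxocarbenium ion may be intercepted by traces of water (loss of the benzyl group as the aldehyde) or over-oxidised before the enol acetate closes the ring. The fallback sets out from alcohol 7 and returns at ketone 15. Gold-catalysed Markovnikov hydration of the alkyne ((Ph3P)AuNTf2, aqueous MeOH) should give 4-[(3S)-3-hydroxy-5-oxohexyl]phenyl pivalate F1. Its dianion (two equivalents of LiN(i-Pr)2, THF, −78 °C; alkoxide plus methyl-side enolate) is added to aldehyde 8 to give the aldol 4-[(3S)-3,7-dihydroxy-7-[4-(methoxymethoxy)phenyl]-5-oxoheptyl]phenyl pivalate F2 as both C7 epimers. Catalytic pyridinium p-toluenesulfonate in warm toluene should dehydrate the benzylic alcohol to the enone 4-[(3S,6E)-3-hydroxy-7-[4-(methoxymethoxy)phenyl]-5-oxohept-6-en-1-yl]phenyl pivalate F3, which closes under the same conditions by 6-endo oxa-Michael addition to the thermodynamically preferred 2,6-cis ketone 15.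

Step 12. Transmetalation and reductive elimination of the doubly ortho-substituted arylzinc may be slower than its proto-demetalation or than decay of the enol triflates. The fallback sets out from ketone 15 and aryllithium 20 (made from 19 as in step 12) and returns at alkenes 22 and 23. Addition of 20 to the ketone at −78 °C in THF, with LaCl3·2LiCl present to suppress enolisation, should give the tertiary benzylic alcohol 4-{2-[(2S,6S)-4-hydroxy-4-[4-methoxy-2,6-bis(methoxymethoxy)phenyl]-6-[4-(methoxymethoxy)phenyl]tetrahydro-2H-pyran-2-yl]ethyl}phenyl pivalate F4 (configuration at C4 immaterial). Catalytic pyridinium p-toluenesulfonate in toluene then dehydrates this very easily ionised alcohol to the mixture of 22 and 23, which enters step 13.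

Step 17. Under the acid needed to cleave four acetals, the free 2'-phenol may add to the enone (flavanone formation), and the benzylic C6–O1 bond may ionise and be captured by a ring A phenol. The fallback sets out from ketone 27 and returns at target 30; it removes the acetals before the enone exists and carries the phenols through the condensation as allyl ethers.
- Methanolic HCl, then K2CO3 in MeOH, should give 1-{2,4-dihydroxy-3-[(2S,4R,6S)-2-[2-(4-hydroxyphenyl)ethyl]-6-(4-hydroxyphenyl)tetrahydro-2H-pyran-4-yl]-6-methoxyphenyl}ethan-1-one F5.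
- Allyl bromide with Cs2CO3 in DMF at 50 °C gives 1-{2,4-bis(allyloxy)-3-[(2S,4R,6S)-2-{2-[4-(allyloxy)phenyl]ethyl}-6-[4-(allyloxy)phenyl]tetrahydro-2H-pyran-4-yl]-6-methoxyphenyl}ethan-1-one F6.
- Claisen–Schmidt condensation with purchased 4-(allyloxy)benzaldehyde (KOH, EtOH) gives (E)-1-{2,4-bis(allyloxy)-3-[(2S,4R,6S)-2-{2-[4-(allyloxy)phenyl]ethyl}-6-[4-(allyloxy)phenyl]tetrahydro-2H-pyran-4-yl]-6-methoxyphenyl}-3-[4-(allyloxy)phenyl]prop-2-en-1-one F7.
- Pd(PPh3)4 (cat.) with K2CO3 in MeOH at rt, in which zerovalent palladium transfers the five allyl groups to methoxide, should release 30 without any acid.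

**Further compounds**

F1 | step 9 | 4-[(3S)-3-hydroxy-5-oxohexyl]phenyl pivalate | CC(=O)C[C@H](CCc1ccc(OC(=O)C(C)(C)C)cc1)O
F2 | step 9 | 4-[(3S)-3,7-dihydroxy-7-[4-(methoxymethoxy)phenyl]-5-oxoheptyl]phenyl pivalate (both C7 epimers) | COCOc1ccc(C(O)CC(=O)C[C@H](CCc2ccc(OC(=O)C(C)(C)C)cc2)O)cc1
F3 | step 9 | 4-[(3S,6E)-3-hydroxy-7-[4-(methoxymethoxy)phenyl]-5-oxohept-6-en-1-yl]phenyl pivalate | O=C(/C=C/c1ccc(OCOC)cc1)C[C@H](CCc1ccc(OC(=O)C(C)(C)C)cc1)O
F4 | step 12 | 4-{2-[(2S,6S)-4-hydroxy-4-[4-methoxy-2,6-bis(methoxymethoxy)phenyl]-6-[4-(methoxymethoxy)phenyl]tetrahydro-2H-pyran-2-yl]ethyl}phenyl pivalate (C4 unspecified) | COCOc1cc(OC)cc(OCOC)c1C2(O)C[C@H](CCc3ccc(OC(=O)C(C)(C)C)cc3)O[C@H](c3ccc(OCOC)cc3)C2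
F5 | step 17 | 1-{2,4-dihydroxy-3-[(2S,4R,6S)-2-[2-(4-hydroxyphenyl)ethyl]-6-(4-hydroxyphenyl)tetrahydro-2H-pyran-4-yl]-6-methoxyphenyl}ethan-1-one | COc1cc(O)c([C@@H]2C[C@H](CCc3ccc(O)cc3)O[C@H](c3ccc(O)cc3)C2)c(O)c1C(C)=O
F6 | step 17 | 1-{2,4-bis(allyloxy)-3-[(2S,4R,6S)-2-{2-[4-(allyloxy)phenyl]ethyl}-6-[4-(allyloxy)phenyl]tetrahydro-2H-pyran-4-yl]-6-methoxyphenyl}ethan-1-one | COc1cc(OCC=C)c([C@@H]2C[C@H](CCc3ccc(OCC=C)cc3)O[C@H](c3ccc(OCC=C)cc3)C2)c(OCC=C)c1C(C)=O
F7 | step 17 | (E)-1-{2,4-bis(allyloxy)-3-[(2S,4R,6S)-2-{2-[4-(allyloxy)phenyl]ethyl}-6-[4-(allyloxy)phenyl]tetrahydro-2H-pyran-4-yl]-6-methoxyphenyl}-3-[4-(allyloxy)phenyl]prop-2-en-1-one | COc1cc(OCC=C)c([C@@H]2C[C@H](CCc3ccc(OCC=C)cc3)O[C@H](c3ccc(OCC=C)cc3)C2)c(OCC=C)c1C(=O)/C=C/c1ccc(OCC=C)cc1
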